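**Plan**

1. Rings: A = para-phenylene, B = the 1,2,3-trioxygenated ring, C = meta-phenylene, D = the ring with one OH. Retrosynthetic cuts, in order: (a) the aryl ether bond between the ring B oxygen (on the carbon next to the bridge carbon) and ring C, as an intramolecular SNAr after a temporary NO2 is placed on ring C; (b) the ring D–CH2CH2–ring C bridge; (c) the ring A–CH2CH2–ring B bridge (both by Wittig olefination, then C=C reduction); (d) the ring A–O–ring D ether (intermolecular SNAr).
2. Enabling feature: the ring C carbon para to its ether carbon (ortho to the benzylic carbon) is a C–H in the target, so it can hold NO2 to activate a C–F bond for the closure and be cleared afterwards (NO2 → NH2 → N2+ → H). The ring B oxygen to be arylated is kept as the only free OH; the other three oxygens are methyl ethers that come with the purchased rings B and D.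
3. Forward order: ring A–O–ring D ether, chain growth to ring B, then to the fluoronitro ring C, giving an open chain of four rings joined by two flexible saturated bridges. The 18-membered ring is closed last at the most hindered ether bond; nitro removal and demethylation finish the route.
4. Stereochemistry: the target has no stereocentre and no C=C bond; both Wittig alkenes are E/Z mixtures that are saturated, so nothing needs control.

Key step: step 13

Remark: alkenes 9 and 16 are expected as E/Z mixtures and are carried on unseparated, so their SMILES are written without double-bond geometry.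

**Route**

Step 1
Reactants: 1 methyl 3-hydroxy-4-methoxybenzoate; 2 4-fluorobenzaldehyde
Product: 3 methyl 3-(4-formylphenoxy)-4-methoxybenzoate
Conditions: K2CO3, DMF, 150 °C
Reagents that add atoms: none
Why: Nucleophilic aromatic substitution in which the para-formyl group activates the C–F bond of 2 toward the phenol of 1 under carbonate base, a diaryl ether synthesis with close precedent for isovanillate esters.

Step 2
Reactants: 3 methyl 3-(4-formylphenoxy)-4-methoxybenzoate
Product: 4 methyl 3-[4-(hydroxymethyl)phenoxy]-4-methoxybenzoate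
Conditions: NaBH4, MeOH/THF, 0 °C
Reagents that add atoms: none
Why: Chemoselective borohydride reduction, since NaBH4 reduces the aryl aldehyde and leaves the methyl benzoate untouched at 0 °C.

Step 3
Reactants: 4 methyl 3-[4-(hydroxymethyl)phenoxy]-4-methoxybenzoate
Product: 5 {4-[2-methoxy-5-(methoxycarbonyl)phenoxy]benzyl}triphenylphosphonium bromide
Conditions: PPh3·HBr, MeCN, reflux
Reagents that add atoms: triphenylphosphine hydrobromide, [Br-].[PH+](c1ccccc1)(c1ccccc1)c1ccccc1
Why: Direct conversion of a benzylic alcohol into its Wittig salt, in which HBr ionises the 4-aryloxybenzyl alcohol and PPh3 captures the benzylic electrophile while the ester is inert.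

Step 4
Reactants: 6 2-hydroxy-3,4-dimethoxybenzaldehyde
Product: 7 3,4-dimethoxy-2-(methoxymethoxy)benzaldehyde
Conditions: MOMCl, i-Pr2NEt, CH2Cl2, 0 °C to rt
Reagents that add atoms: chloromethyl methyl ether (MOMCl), COCCl
Why: Williamson-type O-alkylation that masks the only hydroxyl of 6 as a MOM ether, a group that survives base, hydride, hydrogenation and the Appel reaction and is later removed by acid, to which a fluoronitroarene is inert.

Step 5
Reactants: 5 {4-[2-methoxy-5-(methoxycarbonyl)phenoxy]benzyl}triphenylphosphonium bromide; 7 3,4-dimethoxy-2-(methoxymethoxy)benzaldehyde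
Product: 9 methyl 3-(4-{2-[3,4-dimethoxy-2-(methoxymethoxy)phenyl]ethenyl}phenoxy)-4-methoxybenzoate (E/Z mixture), via phosphonium ylide 8 (not isolated)
Conditions: K2CO3, 18-crown-6 (cat.), CH2Cl2, reflux
Reagents that add atoms: none
Why: Wittig olefination in which the semi-stabilised benzylic ylide, formed under solid–liquid phase-transfer conditions that spare the methyl ester, condenses with the aldehyde; the alkene geometry is of no consequence.

Step 6
Reactants: 9 methyl 3-(4-{2-[3,4-dimethoxy-2-(methoxymethoxy)phenyl]ethenyl}phenoxy)-4-methoxybenzoate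
Product: 10 methyl 3-(4-{2-[3,4-dimethoxy-2-(methoxymethoxy)phenyl]ethyl}phenoxy)-4-methoxybenzoate
Conditions: H2 (1 atm), 10% Pd/C, EtOAc, Et3N (trace), rt
Reagents that add atoms: none
Why: Heterogeneous catalytic hydrogenation of the stilbene at a stage where no nitro group or halogen is present; MOM ether, methyl ester and diaryl ether are stable.

Step 7
Reactants: 10 methyl 3-(4-{2-[3,4-dimethoxy-2-(methoxymethoxy)phenyl]ethyl}phenoxy)-4-methoxybenzoate
Product: 11 [3-(4-{2-[3,4-dimethoxy-2-(methoxymethoxy)phenyl]ethyl}phenoxy)-4-methoxyphenyl]methanol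
Conditions: LiAlH4, THF, 0 °C
Reagents that add atoms: none
Why: Hydride reduction of the methyl ester to the benzylic alcohol; the ethers and the MOM acetal are inert to LiAlH4.

Step 8
Reactants: 11 [3-(4-{2-[3,4-dimethoxy-2-(methoxymethoxy)phenyl]ethyl}phenoxy)-4-methoxyphenyl]methanol
Product: 12 4-(bromomethyl)-2-(4-{2-[3,4-dimethoxy-2-(methoxymethoxy)phenyl]ethyl}phenoxy)-1-methoxybenzene
Conditions: CBr4, PPh3, CH2Cl2, 0 °C
Reagents that add atoms: carbon tetrabromide, BrC(Br)(Br)Br
Why: Appel bromination under neutral conditions, chosen over HBr-based methods so that the acid-labile MOM ether survives; the electron-rich benzylic bromide is used without chromatography.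

Step 9
Reactants: 12 4-(bromomethyl)-2-(4-{2-[3,4-dimethoxy-2-(methoxymethoxy)phenyl]ethyl}phenoxy)-1-methoxybenzene
Product: 13 [3-(4-{2-[3,4-dimethoxy-2-(methoxymethoxy)phenyl]ethyl}phenoxy)-4-methoxybenzyl]triphenylphosphonium bromide
Conditions: PPh3, toluene, 80 °C
Reagents that add atoms: triphenylphosphine, c1ccc(cc1)P(c1ccccc1)c1ccccc1
Why: SN2 quaternisation of PPh3 by the reactive 4-methoxybenzyl-type bromide, with the salt expected to precipitate from toluene.

Step 10
Reactants: 13 [3-(4-{2-[3,4-dimethoxy-2-(methoxymethoxy)phenyl]ethyl}phenoxy)-4-methoxybenzyl]triphenylphosphonium bromide; 14 5-fluoro-2-nitrobenzaldehyde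
Product: 16 2-{2-[3-(4-{2-[3,4-dimethoxy-2-(methoxymethoxy)phenyl]ethyl}phenoxy)-4-methoxyphenyl]ethenyl}-4-fluoro-1-nitrobenzene (E/Z mixture), via phosphonium ylide 15 (not isolated)
Conditions: NaN(SiMe3)2, THF, −78 °C; then 14, −78 °C to rt
Reagents that add atoms: none
Why: Wittig olefination in which the ylide is preformed with a non-nucleophilic amide base at low temperature, so that no free base meets the SNAr-labile C–F bond and the ylide adds to the strongly electrophilic ortho-nitrobenzaldehyde faster than to any other site.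

Step 11
Reactants: 16 2-{2-[3-(4-{2-[3,4-dimethoxy-2-(methoxymethoxy)phenyl]ethyl}phenoxy)-4-methoxyphenyl]ethenyl}-4-fluoro-1-nitrobenzene
Product: 17 2-{2-[3-(4-{2-[3,4-dimethoxy-2-(methoxymethoxy)phenyl]ethyl}phenoxy)-4-methoxyphenyl]ethyl}-4-fluoro-1-nitrobenzene
Conditions: TsNHNH2, NaOAc, DME/H2O, reflux
Reagents that add atoms: none
Why: Diimide reduction, in which diimide from thermal fragmentation of tosylhydrazide transfers H2 to the C=C bond in a concerted syn fashion and leaves the nitro group and the C–F bond untouched, which H2 over palladium would not.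

Step 12
Reactants: 17 2-{2-[3-(4-{2-[3,4-dimethoxy-2-(methoxymethoxy)phenyl]ethyl}phenoxy)-4-methoxyphenyl]ethyl}-4-fluoro-1-nitrobenzene
Product: 18 6-{2-[4-(5-[2-(5-fluoro-2-nitrophenyl)ethyl]-2-methoxyphenoxy)phenyl]ethyl}-2,3-dimethoxyphenol
Conditions: HCl (cat.), MeOH/THF, 50 °C
Reagents that add atoms: none
Why: Acid-catalysed acetal exchange removes the MOM group; methyl ethers, the diaryl ether and the fluoronitroarene are inert to methanolic HCl.

Step 13
Reactants: 18 6-{2-[4-(5-[2-(5-fluoro-2-nitrophenyl)ethyl]-2-methoxyphenoxy)phenyl]ethyl}-2,3-dimethoxyphenol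
Product: 21 nitro macrocycle (marchantin H tri-O-methyl ether carrying NO2 on ring C, para to the ring B–O–ring C ether carbon and ortho to the ring C benzylic carbon), via cesium phenoxide 19 (not isolated), via Meisenheimer adduct 20 (not isolated)
Conditions: Cs2CO3, DMF (0.002 M, slow addition of 18), 60 °C, Ar
Reagents that add atoms: none
Why: Cs2CO3 converts the single free phenol of 18 into the cesium phenoxide 19, whose oxygen adds to the fluorine-bearing carbon of ring C, para to the nitro group, to give the nitronate-stabilised Meisenheimer adduct 20, which expels fluoride and rearomatises. The closest known reaction type is the intramolecular SNAr macro-etherification of nitro-activated aryl fluorides used for cyclophane-type diaryl ethers. One ring closes, the 18-membered ring, in the macrocyclisation mode: the two ends of the open chain ring B–bridge–ring A–O–ring D–bridge–ring C meet, with the attacking oxygen staying outside ring B and the attacked carbon inside ring C. No stereocentre is formed, and should the nitro-bearing ring C rotate slowly through the macrocycle, the resulting conformers would be mirror images that converge once the nitro group is removed. The step needs intra- over intermolecular substitution, secured by high dilution with slow addition and by the two flexible saturated bridges, and it needs site selectivity, secured because 18 holds only one free OH (the other three oxygens are methyl ethers) and only one activated C–F bond. The nitro group is placed para and not ortho to the reacting carbon so that it adds no steric load to an ether oxygen already flanked by the bridge and a methoxy group.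

Step 14
Reactants: 21 nitro macrocycle
Product: 22 amino macrocycle (marchantin H tri-O-methyl ether carrying NH2 on ring C at the former nitro position)
Conditions: H2 (1 atm), 10% Pd/C, EtOAc/MeOH, rt
Reagents that add atoms: none
Why: Catalytic hydrogenation of the nitroarene to the aniline; aryl and methyl ethers are stable and no other reducible group remains.

Step 15
Reactants: 22 amino macrocycle
Product: 24 marchantin H tri-O-methyl ether, via diazonium chloride 23 (not isolated)
Conditions: NaNO2, aq. HCl, THF, 0 °C; then 50% aq. H3PO2, 0 °C to rt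
Reagents that add atoms: none
Why: Hydrodediazoniation, in which diazotisation of the aniline and radical-chain reduction of the diazonium salt by H3PO2 put hydrogen at the former nitro position; the large excess of the P–H donor should trap the aryl radical before it can add to a neighbouring ring.

Step 16
Reactants: 24 marchantin H tri-O-methyl ether
Product: 25 marchantin H
Conditions: BBr3, CH2Cl2, −78 °C to rt; then H2O
Reagents that add atoms: none
Why: Lewis-acid cleavage of the three aryl methyl ethers by BBr3 (boron coordination, bromide attack at methyl), under which the two diaryl ether bonds are not cleaved.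

**Compound list**

1 | methyl 3-hydroxy-4-methoxybenzoate | COC(=O)c1ccc(OC)c(O)c1 | starting material
2 | 4-fluorobenzaldehyde | O=Cc1ccc(F)cc1 | starting material
3 | methyl 3-(4-formylphenoxy)-4-methoxybenzoate | COC(=O)c1ccc(OC)c(Oc2ccc(C=O)cc2)c1 | intermediate
4 | methyl 3-[4-(hydroxymethyl)phenoxy]-4-methoxybenzoate | COC(=O)c1ccc(OC)c(Oc2ccc(CO)cc2)c1 | intermediate
5 | {4-[2-methoxy-5-(methoxycarbonyl)phenoxy]benzyl}triphenylphosphonium bromide | COC(=O)c1ccc(OC)c(Oc2ccc(C[P+](c3ccccc3)(c3ccccc3)c3ccccc3)cc2)c1.[Br-] | intermediate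
6 | 2-hydroxy-3,4-dimethoxybenzaldehyde | COc1ccc(C=O)c(O)c1OC | starting material
7 | 3,4-dimethoxy-2-(methoxymethoxy)benzaldehyde | COCOc1c(C=O)ccc(OC)c1OC | intermediate
8 | phosphonium ylide from 5, not isolated | COC(=O)c1ccc(OC)c(Oc2ccc(C=P(c3ccccc3)(c3ccccc3)c3ccccc3)cc2)c1 | intermediate
9 | methyl 3-(4-{2-[3,4-dimethoxy-2-(methoxymethoxy)phenyl]ethenyl}phenoxy)-4-methoxybenzoate, E/Z mixture | COC(=O)c1ccc(OC)c(Oc2ccc(C=Cc3ccc(OC)c(OC)c3OCOC)cc2)c1 | intermediate
10 | methyl 3-(4-{2-[3,4-dimethoxy-2-(methoxymethoxy)phenyl]ethyl}phenoxy)-4-methoxybenzoate | COC(=O)c1ccc(OC)c(Oc2ccc(CCc3ccc(OC)c(OC)c3OCOC)cc2)c1 | intermediate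
11 | [3-(4-{2-[3,4-dimethoxy-2-(methoxymethoxy)phenyl]ethyl}phenoxy)-4-methoxyphenyl]methanol | OCc1ccc(OC)c(Oc2ccc(CCc3ccc(OC)c(OC)c3OCOC)cc2)c1 | intermediate
12 | 4-(bromomethyl)-2-(4-{2-[3,4-dimethoxy-2-(methoxymethoxy)phenyl]ethyl}phenoxy)-1-methoxybenzene | BrCc1ccc(OC)c(Oc2ccc(CCc3ccc(OC)c(OC)c3OCOC)cc2)c1 | intermediate
13 | [3-(4-{2-[3,4-dimethoxy-2-(methoxymethoxy)phenyl]ethyl}phenoxy)-4-methoxybenzyl]triphenylphosphonium bromide | COc1ccc(C[P+](c2ccccc2)(c2ccccc2)c2ccccc2)cc1Oc1ccc(CCc2ccc(OC)c(OC)c2OCOC)cc1.[Br-] | intermediate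
14 | 5-fluoro-2-nitrobenzaldehyde | O=Cc1cc(F)ccc1[N+](=O)[O-] | starting material
15 | phosphonium ylide from 13, not isolated | COc1ccc(C=P(c2ccccc2)(c2ccccc2)c2ccccc2)cc1Oc1ccc(CCc2ccc(OC)c(OC)c2OCOC)cc1 | intermediate
16 | 2-{2-[3-(4-{2-[3,4-dimethoxy-2-(methoxymethoxy)phenyl]ethyl}phenoxy)-4-methoxyphenyl]ethenyl}-4-fluoro-1-nitrobenzene, E/Z mixture | COc1ccc(C=Cc2cc(F)ccc2[N+](=O)[O-])cc1Oc1ccc(CCc2ccc(OC)c(OC)c2OCOC)cc1 | intermediate
17 | 2-{2-[3-(4-{2-[3,4-dimethoxy-2-(methoxymethoxy)phenyl]ethyl}phenoxy)-4-methoxyphenyl]ethyl}-4-fluoro-1-nitrobenzene | COc1ccc(CCc2cc(F)ccc2[N+](=O)[O-])cc1Oc1ccc(CCc2ccc(OC)c(OC)c2OCOC)cc1 | intermediate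
18 | 6-{2-[4-(5-[2-(5-fluoro-2-nitrophenyl)ethyl]-2-methoxyphenoxy)phenyl]ethyl}-2,3-dimethoxyphenol | COc1ccc(CCc2cc(F)ccc2[N+](=O)[O-])cc1Oc1ccc(CCc2ccc(OC)c(OC)c2O)cc1 | intermediate
19 | cesium phenoxide of 18, not isolated | COc1ccc(CCc2cc(F)ccc2[N+](=O)[O-])cc1Oc1ccc(CCc2ccc(OC)c(OC)c2[O-])cc1.[Cs+] | intermediate
20 | Meisenheimer adduct (macrocyclic cesium nitronate with F and the ring B oxygen on the same ring C carbon), not isolated | COc1ccc2cc1Oc1ccc(cc1)CCc1ccc(OC)c(OC)c1OC1(F)C=CC(=[N+]([O-])[O-])C(=C1)CC2.[Cs+] | intermediate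
21 | nitro macrocycle: marchantin H tri-O-methyl ether with NO2 on ring C para to the ether carbon | COc1ccc2cc1Oc1ccc(cc1)CCc1ccc(OC)c(OC)c1Oc1ccc([N+](=O)[O-])c(c1)CC2 | intermediate
22 | amino macrocycle: marchantin H tri-O-methyl ether with NH2 on ring C para to the ether carbon | COc1ccc2cc1Oc1ccc(cc1)CCc1ccc(OC)c(OC)c1Oc1ccc(N)c(c1)CC2 | intermediate
23 | diazonium chloride of 22, not isolated | COc1ccc2cc1Oc1ccc(cc1)CCc1ccc(OC)c(OC)c1Oc1ccc([N+]#N)c(c1)CC2.[Cl-] | intermediate
24 | marchantin H tri-O-methyl ether | COc1ccc2cc1Oc1ccc(cc1)CCc1ccc(OC)c(OC)c1Oc1cccc(c1)CC2 | intermediate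
25 | marchantin H | Oc1ccc2cc1Oc1ccc(cc1)CCc1ccc(O)c(O)c1Oc1cccc(c1)CC2 | target

**Totals**

Total step count: 16. Longest linear sequence: 15 steps (steps 1–3 and 5–16, from compound 1); step 4 is a one-step side branch.

**Steps most likely to fail**

Step 13. Chain-to-chain substitution leading to oligomers may outrun ring closure, because the attacking oxygen is flanked on both sides, and prolonged basic heating may degrade the nitroarene before it closes. The fallback closes the same ether bond by copper-catalysed Ullmann coupling with no activating group. It sets out from phosphonium salt 13. Its ylide 15 (NaN(SiMe3)2, THF, −78 °C) is condensed with commercial 3-iodobenzaldehyde to give the iodostilbene 1-iodo-3-{2-[3-(4-{2-[3,4-dimethoxy-2-(methoxymethoxy)phenyl]ethyl}phenoxy)-4-methoxyphenyl]ethenyl}benzene F1. Diimide (TsNHNH2, NaOAc, DME/H2O, reflux) should saturate the alkene without touching the C–I bond and give the iodo-bibenzyl F2. Methanolic HCl then removes the MOM group to give the iodophenol 6-{2-[4-(5-[2-(3-iodophenyl)ethyl]-2-methoxyphenoxy)phenyl]ethyl}-2,3-dimethoxyphenol F3. Copper monoiodide (CuI), picolinic acid and K3PO4 in DMSO at 90 °C under high dilution, a system that accepts phenols substituted at both ortho positions, should then give marchantin H tri-O-methyl ether. The fallback comes back to the route at compound 24, and steps 14 and 15 fall away.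

Step 10. The ylide or residual base may attack the activated C–F bond or transfer an electron to the nitroarene instead of adding to the aldehyde, the electron-rich benzylic phosphonium salt may decompose, and the diimide reduction that follows may stall. The fallback makes the saturated bridge directly by a B-alkyl Suzuki–Miyaura coupling. It sets out from alcohol 11. MnO2 in CH2Cl2 gives the aldehyde 3-(4-{2-[3,4-dimethoxy-2-(methoxymethoxy)phenyl]ethyl}phenoxy)-4-methoxybenzaldehyde F4. Methylenation (MePPh3Br, KOt-Bu, THF) gives the styrene 4-ethenyl-2-(4-{2-[3,4-dimethoxy-2-(methoxymethoxy)phenyl]ethyl}phenoxy)-1-methoxybenzene F5. Anti-Markovnikov hydroboration with 9-BBN in THF gives the B-(2-arylethyl)-9-borabicyclo[3.3.1]nonane F6, which is used in solution. Coupling with commercial 2-bromo-4-fluoro-1-nitrobenzene (PdCl2(dppf), anhydrous K3PO4, THF/DMF, 60 °C) should give the fluoronitro bibenzyl. The fallback comes back to the route at compound 17 and replaces steps 8 to 11.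

Step 15. The aryl radical (or cation) released from the diazonium salt may add to the neighbouring ring D across the two-carbon bridge, a Pschorr-type closure to a dihydrophenanthrene, or be captured by water as a phenol, instead of being reduced. The fallback avoids the diazonium salt by palladium-catalysed reductive denitration. It sets out from nitro macrocycle 21: Pd(acac)2, BrettPhos, K3PO4 and 2-propanol in dioxane at 130 °C. The sequence is oxidative addition of the Ar–NO2 bond to zerovalent palladium, exchange of nitrite for isopropoxide, β-hydride elimination and C–H reductive elimination. It comes back to the route at compound 24 and bypasses compounds 22 and 23; no new compound arises (F0).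

**Further compounds**

F1 | step 13 | 1-iodo-3-{2-[3-(4-{2-[3,4-dimethoxy-2-(methoxymethoxy)phenyl]ethyl}phenoxy)-4-methoxyphenyl]ethenyl}benzene, E/Z mixture | COc1ccc(C=Cc2cccc(I)c2)cc1Oc1ccc(CCc2ccc(OC)c(OC)c2OCOC)cc1
F2 | step 13 | 1-iodo-3-{2-[3-(4-{2-[3,4-dimethoxy-2-(methoxymethoxy)phenyl]ethyl}phenoxy)-4-methoxyphenyl]ethyl}benzene | COc1ccc(CCc2cccc(I)c2)cc1Oc1ccc(CCc2ccc(OC)c(OC)c2OCOC)cc1
F3 | step 13 | 6-{2-[4-(5-[2-(3-iodophenyl)ethyl]-2-methoxyphenoxy)phenyl]ethyl}-2,3-dimethoxyphenol | COc1ccc(CCc2cccc(I)c2)cc1Oc1ccc(CCc2ccc(OC)c(OC)c2O)cc1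
F4 | step 10 | 3-(4-{2-[3,4-dimethoxy-2-(methoxymethoxy)phenyl]ethyl}phenoxy)-4-methoxybenzaldehyde | COc1ccc(C=O)cc1Oc1ccc(CCc2ccc(OC)c(OC)c2OCOC)cc1
F5 | step 10 | 4-ethenyl-2-(4-{2-[3,4-dimethoxy-2-(methoxymethoxy)phenyl]ethyl}phenoxy)-1-methoxybenzene | COc1ccc(C=C)cc1Oc1ccc(CCc2ccc(OC)c(OC)c2OCOC)cc1
F6 | step 10 | 9-{2-[3-(4-{2-[3,4-dimethoxy-2-(methoxymethoxy)phenyl]ethyl}phenoxy)-4-methoxyphenyl]ethyl}-9-borabicyclo[3.3.1]nonane | COc1ccc(CCB2C3CCCC2CCC3)cc1Oc1ccc(CCc2ccc(OC)c(OC)c2OCOC)cc1
F0 | step 15 | none | none
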